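**Plan**

- Retrosynthesis cuts C13'–C1 first (radical 5-exo closure onto the C1=C5–C4=C15 diene), then C4=C15 (methylenation of a C4 ketone), C2–C3 (furan-to-cyclopentenone rearrangement), C11'–C13' (iodomethylation) and C3–C11' (acylation of the seco-eudesmanolide enolate by a ring-fused 2-furoyl chloride).
- Guaiane half, forward: butenolide, trans-lactone, seven-membered enone by ring-closing metathesis, C10 methyl by cuprate addition, furan annulation.
- Seco-eudesmane half, forward: Sharpless epoxide joined to a citronellal dithiane, malonate opening to the cis-lactone, ring A by aldol condensation, exocyclic methylene.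
- Union and finish: C-acylation, iodomethylation, reduction, Piancatelli rearrangement, acetylation, methylenation, radical closure to the bicyclo[2.2.1]heptene, α-methylenation of the guaiane lactone, desilylation.
- Stereochemistry: C8 from (R)-epichlorohydrin, C7 and C10 by substrate-controlled conjugate additions; C4' from (S)-citronellal; C7'/C8' from the Sharpless epoxide; C11' by convex-face alkylation; C2/C3 trans by conrotatory closure; C1 by the tether.

Key step: step 27

Remark: locants follow the natural product (guaiane half C1–C15, seco-eudesmane half C1'–C15', C11' the spiro carbon), and (E)-penta-2,4-dien-1-ol is taken as a purchasable diene alcohol.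

**Guaiane half (furoic acid 16)**

Step 1
Reactants: 1 (R)-epichlorohydrin
Product: 3 (R)-2-allyloxirane, via (R)-1-chloropent-4-en-2-ol 2 (not isolated)
Conditions: CH2=CHMgBr, CuI (cat.), THF, −40 °C; then NaOH (aq.), 25 °C
Reagents that add atoms: vinylmagnesium bromide, C=C[Mg]Br
Why: Copper-catalysed Grignard opening of the epoxide at its unsubstituted carbon, then Williamson-type closure of the chlorohydrin, should leave the future C8 stereocentre untouched.

Step 2
Reactants: 3 (R)-2-allyloxirane
Product: 6 (R)-5-allylfuran-2(5H)-one, via seleno hydroxy acid 4 (not isolated), via selenolactone 5 (not isolated)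
Conditions: PhSeCH2CO2H, LiN(iPr)2 (2.1 equiv), THF, −78 → 25 °C; AcOH, 60 °C; then H2O2 (30 %), pyridine, CH2Cl2, 0 °C
Reagents that add atoms: (phenylselanyl)acetic acid, OC(=O)C[Se]c1ccccc1
Why: The dianion of the selenoacetic acid should open the epoxide at the terminal carbon, acid closes the γ-lactone and selenoxide syn-elimination gives the butenolide with C8 retained.

Step 3
Reactants: 6 (R)-5-allylfuran-2(5H)-one
Product: 8 S-ethyl 2-[(2R,3R)-2-allyl-5-oxooxolan-3-yl]ethanethioate (7,8-trans), via trimethylsilyl ketene acetal 7 (not isolated)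
Conditions: CH2=C(OSiMe3)SEt, t-BuMe2SiOTf (10 mol %), CH2Cl2, −78 °C; then 1 M HCl, THF
Reagents that add atoms: 1-(ethylsulfanyl)-1-(trimethylsilyloxy)ethene, C=C(O[Si](C)(C)C)SCC
Why: Mukaiyama–Michael addition of the ketene silyl thioacetal to the butenolide should occur anti to the C8 allyl group, which sets C7 trans to C8.

Step 4
Reactants: 8 trans-lactone thioester
Product: 9 1-[(2R,3S)-2-allyl-5-oxooxolan-3-yl]but-3-en-2-one
Conditions: CH2=CHSnBu3, Pd2(dba)3 (2.5 mol %), P(2-furyl)3, CuO2PPh2 (1.2 equiv), THF, 50 °C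
Reagents that add atoms: tributyl(vinyl)stannane, C=C[Sn](CCCC)(CCCC)CCCC
Why: Liebeskind–Srogl-type ketone synthesis from a thioester and an organostannane should replace the thiolate by vinyl under neutral conditions that spare the lactone.

Step 5
Reactants: 9 vinyl ketone
Product: 10 (3aS,8aR)-3a,4,8,8a-tetrahydro-2H-cyclohepta[b]furan-2,5(3H)-dione (trans-fused; C5 ketone, C1=C10 alkene)
Conditions: (H2IMes)(PCy3)Cl2Ru=CHPh (second-generation Grubbs catalyst, 5 mol %), CH2Cl2 (2 mM), 40 °C
Reagents that add atoms: none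
Why: Ring-closing metathesis between the enone vinyl group and the allyl group should close the seven-membered ring with loss of ethylene, the trans-lactone holding the two chains gauche.

Step 6
Reactants: 10 cycloheptenone lactone
Product: 11 C1=C5 trimethylsilyl enol ether of the 10-methyl ketone (methyl anti to O-8)
Conditions: Me2CuLi, Me3SiCl, THF–Et2O, −78 °C; Et3N quench
Reagents that add atoms: lithium dimethylcuprate, [Li+].C[Cu-]C; chlorotrimethylsilane, C[Si](C)(C)Cl
Why: Gilman conjugate addition with in situ silylation should deliver methyl to C10 anti to the C8–O bond (pseudo-axial attack, as in 5-substituted cycloalkenones) and fixes the enolate as the C1=C5 silyl enol ether.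

Step 7
Reactants: 11 silyl enol ether
Product: 12 β-keto acetal (C1 carries CH(OMe)2, the future C2)
Conditions: HC(OMe)3, Me3SiOTf (10 mol %), CH2Cl2, −78 °C
Reagents that add atoms: trimethyl orthoformate, COC(OC)OC
Why: The Lewis-acid-catalysed Mukaiyama-type reaction of a silyl enol ether with an orthoformate should functionalise C1 only; the C1 configuration is irrelevant because it becomes a furan carbon.

Step 8
Reactants: 12 β-keto acetal
Product: 14 methyl 2-furoate fused at the furan 3,4-positions to the seven-membered ring, via glycidic ester 13 (not isolated)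
Conditions: ClCH2CO2Me, NaOMe, THF, −10 → 25 °C; then p-TsOH (cat.), PhMe, 110 °C
Reagents that add atoms: methyl chloroacetate, COC(=O)CCl
Why: Darzens condensation at the C5 ketone gives a glycidic ester that should aromatise with loss of two methanol (the classical β-keto acetal route to 3-substituted 2-furoates), which places the ester carbon (C3) on the furan carbon C4 next to C5.

Step 9
Reactants: 14 methyl furoate
Product: 16 fused 2-furoic acid with intact trans-lactone, via dilithium hydroxy dicarboxylate 15 (not isolated)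
Conditions: LiOH, THF–H2O, 25 °C; then 1 M HCl to pH 2, 40 °C
Reagents that add atoms: lithium hydroxide, [Li+].[OH-]
Why: Saponification cleaves both the methyl ester and the lactone, and acidification should re-close the trans γ-lactone while the furoic acid stays free.

**Dithiane 21**

Step 10
Reactants: 17 (S)-citronellal
Product: 18 (S)-citronellal dimethyl acetal
Conditions: HC(OMe)3, MeOH, pyridinium p-toluenesulfonate (cat.), 25 °C
Reagents that add atoms: trimethyl orthoformate, COC(OC)OC
Why: Mild acetalisation masks the aldehyde (C10') so that the trisubstituted alkene can be cleaved next.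

Step 11
Reactants: 18 acetal
Product: 19 (S)-6,6-dimethoxy-4-methylhexan-1-ol
Conditions: O3, CH2Cl2–MeOH, −78 °C; then NaBH4, −78 → 0 °C
Reagents that add atoms: ozone, O=[O+][O-]
Why: Ozonolysis with borohydride work-up should cut the isopropylidene end to the primary alcohol (C1') without touching the acetal or C4'.

Step 12
Reactants: 19 alcohol
Product: 20 tert-butyldiphenylsilyl (TBDPS) ether of 19
Conditions: t-BuPh2SiCl, imidazole, CH2Cl2, 25 °C
Reagents that add atoms: tert-butyl(chloro)diphenylsilane, CC(C)(C)[Si](Cl)(c1ccccc1)c1ccccc1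
Why: Standard silylation gives an ether meant to last until the final fluoride treatment.

Step 13
Reactants: 20 silyl ether acetal
Product: 21 2-[(S)-2-methyl-5-(TBDPS-oxy)pentyl]-1,3-dithiane
Conditions: HS(CH2)3SH, BF3·OEt2 (cat.), CH2Cl2, −20 °C
Reagents that add atoms: propane-1,3-dithiol, SCCCS
Why: Lewis-acid transthioacetalisation gives the dithiane needed for Corey–Seebach umpolung at C10'.

**Seco-eudesmane half (lactone 31)**

Step 14
Reactants: 22 (E)-penta-2,4-dien-1-ol
Product: 23 (2S,3S)-2,3-epoxypent-4-en-1-ol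
Conditions: Ti(OiPr)4 (cat.), L-(+)-diisopropyl tartrate, t-BuOOH, 4 Å molecular sieves, CH2Cl2, −20 °C
Reagents that add atoms: tert-butyl hydroperoxide, CC(C)(C)OO
Why: Sharpless asymmetric epoxidation with the L-tartrate should epoxidise only the allylic-alcohol double bond to the (2S,3S)-epoxide, which fixes C8' and, after later inversion, C7'.

Step 15
Reactants: 23 epoxy alcohol; 21 dithiane
Product: 25 (2S,3S)-2-[(2-alkyl-1,3-dithian-2-yl)methyl]-3-vinyloxirane (alkyl = side chain of 21), via epoxy triflate 24 (not isolated)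
Conditions: 23: n-BuLi, THF, −78 °C, then Tf2O; 21: t-BuLi, THF–HMPA, −78 °C; combine, −78 → −30 °C
Reagents that add atoms: trifluoromethanesulfonic anhydride, O=S(=O)(OS(=O)(=O)C(F)(F)F)C(F)(F)F (its atoms appear only in 24)
Why: In this Corey–Seebach alkylation the lithiated dithiane should displace the primary triflate by SN2 far faster than it opens the disubstituted epoxide, joining C9' to C10'.

Step 16
Reactants: 25 vinyl epoxide
Product: 26 cis-4-vinyl-5-(dithianylmethyl)-γ-butyrolactone bearing CO2Me at C11' (epimers at C11')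
Conditions: CH2(CO2Me)2, NaH, THF, 65 °C
Reagents that add atoms: dimethyl malonate, COC(=O)CC(=O)OC
Why: Sodium malonate should open the vinyl epoxide by SN2 at the allylic carbon C7' with inversion and the C8' alkoxide then lactonises, so the trans-epoxide becomes the cis-β,γ-disubstituted lactone.

Step 17
Reactants: 26 carbomethoxy lactone
Product: 27 cis-lactone with C11'H2
Conditions: LiCl, H2O, DMSO, 150 °C
Reagents that add atoms: none
Why: Krapcho dealkoxycarbonylation removes the extra ester from C11'.

Step 18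
Reactants: 27 dithiane lactone
Product: 28 C10' ketone
Conditions: PhI(O2CCF3)2, MeCN–H2O (9:1), 0 °C
Reagents that add atoms: water, O
Why: Oxidative dethioacetalisation with the hypervalent iodine reagent should unmask the ketone under near-neutral conditions that spare the vinyl group, the lactone and the silyl ether.

Step 19
Reactants: 28 keto lactone
Product: 30 ring A enone (C10' ketone, C5'=C6', cis-fused 12',8'-olide), via keto aldehyde 29 (not isolated)
Conditions: O3, CH2Cl2, −78 °C; PPh3; then Bn2NH·CF3CO2H (20 mol %), PhH, 50 °C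
Reagents that add atoms: ozone, O=[O+][O-]
Why: Ozonolysis gives the C6' aldehyde and the ammonium-salt-catalysed intramolecular aldol condensation should close ring A through C5' only (C9' would give a four-membered ring), the buffered medium limiting β-elimination of the lactone oxygen and the cis fusion being the stable one.

Step 20
Reactants: 30 enone
Product: 31 seco-eudesmanolide diene lactone (C10'=C14', C5'=C6', C11'H2, O-TBDPS)
Conditions: Cp2Ti(μ-Cl)(μ-CH2)AlMe2 (1.1 equiv), pyridine, THF–PhMe, −40 → 0 °C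
Reagents that add atoms: Tebbe reagent, C[Al](C)C[Ti](Cl)(C1C=CC=C1)C1C=CC=C1
Why: Tebbe methylenation is not basic and prefers ketones over lactones, so it should give the exocyclic diene without β-elimination at C8'.

**Union and finish**

Step 21
Reactants: 16 furoic acid; 31 diene lactone
Product: 33 β-keto lactone (C11' acylated by the furoyl group, ketone carbon = C3; epimers at C11'), via acid chloride 32 (not isolated)
Conditions: 16: (COCl)2, DMF (cat.), CH2Cl2, 0 → 25 °C, evaporate; 31: LiN(SiMe3)2 (2.1 equiv), THF, −78 °C; add 32, −78 °C; AcOH quench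
Reagents that add atoms: oxalyl chloride, O=C(Cl)C(=O)Cl (chlorine appears only in 32)
Why: Crossed Claisen-type C-acylation of the lactone lithium enolate by the furoyl chloride should form C3–C11', the second equivalent of base storing the product as its stabilised enolate.

Step 22
Reactants: 33 β-keto lactone
Product: 34 11'-iodomethyl β-keto lactone (C13' cis to H-7')
Conditions: NaH (1.1 equiv), CH2I2 (5 equiv), THF–DMPU, 0 → 25 °C
Reagents that add atoms: diiodomethane, ICI
Why: C-Alkylation of the β-keto lactone enolate with diiodomethane (as for Dowd–Beckwith precursors) should occur on the convex face of the cis-fused lactone, anti to the C7'–C6' bond, which sets C11' with C13' cis to H-7' and the furoyl group on the concave face.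

Step 23
Reactants: 34 iodomethyl β-keto lactone
Product: 35 furylcarbinol (both C3 epimers)
Conditions: NaBH4, CeCl3·7H2O, MeOH–THF, −20 °C
Reagents that add atoms: none
Why: Luche-type borohydride reduction should reduce only the furyl ketone; the carbinol configuration is immaterial because this centre is ionised next.

Step 24
Reactants: 35 furylcarbinol
Product: 36 hydroxy enone (C4 ketone, C1=C5, 2-OH trans to C3–C11')
Conditions: Dy(OTf)3 (10 mol %), MeCN–H2O (5:1), 80 °C
Reagents that add atoms: water, O
Why: In the Piancatelli rearrangement, ionisation of the furylcarbinol, addition of water at C2, ring opening and conrotatory 4π closure should give the 4-hydroxy-5-substituted cyclopentenone with C2–OH and C3–C11' trans, closure being expected anti to the iodomethyl arm with the tied-back lactone carbonyl turned toward the C4 oxygen, while the quaternary C11' excludes dehydration.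

Step 25
Reactants: 36 hydroxy enone
Product: 37 2-acetate
Conditions: Ac2O, pyridine, DMAP (cat.), CH2Cl2, 0 °C
Reagents that add atoms: acetic anhydride, CC(=O)OC(C)=O
Why: DMAP-catalysed acetylation of the secondary alcohol is mild enough not to eliminate the β-acetoxy ketone.

Step 26
Reactants: 37 acetoxy enone
Product: 38 C11'-iodomethyl spirolactone carrying the 2-acetoxy-guaia-1(5),4(15)-diene at C3 (O-TBDPS at C1')
Conditions: Cp2Ti(μ-Cl)(μ-CH2)AlMe2 (1.2 equiv), pyridine, THF–PhMe, −40 → 0 °C
Reagents that add atoms: Tebbe reagent, C[Al](C)C[Ti](Cl)(C1C=CC=C1)C1C=CC=C1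
Why: Tebbe methylenation of the C4 ketone, non-basic and selective for ketones over the acetate and both lactones, should give the C1=C5–C4=C15 diene without loss of acetate or migration of the new alkene.

Step 27
Reactants: 38 iodo diene
Product: 39 bicyclo[2.2.1]heptene (C13'–C1 bond formed; C11 still CH2; O-TBDPS at C1')
Conditions: Bu3SnH (1.3 equiv, syringe pump), AIBN (0.2 equiv), PhH (0.005 M), 80 °C
Reagents that add atoms: none
Why: The tributyltin radical abstracts iodine and the primary C13' radical adds 5-exo-trig to C1, the terminus of the C1=C5–C4=C15 diene, forming C13'–C1, the cyclopentane C13'–C11'–C3–C2–C1 and hence the bicyclo[2.2.1]heptene, after which the C5–C4–C15 allyl radical takes hydrogen from Bu3SnH at C15. The closest known reaction type is the tin-hydride 5-exo cyclisation of alkyl radicals onto 1,3-dienes with reduction of the allyl radical at its less substituted end, together with closure of 2-(cyclopent-3-enyl)ethyl radicals to norbornyl radicals. The only new stereocentre, C1, is dictated by the C3–C11' bond, because the two-atom tether can reach C1 only on the cyclopentene face that carries C11'. The step needs attack at C1 and not at C5, C4 or C15: closure at C4 would be 4-exo and at C15 5-endo, and addition at C5 would give a non-allylic radical, whereas addition at C1 gains allylic stabilisation. It must also leave the ring A diene alone, which is secured by C13' lying on the convex lactone face, turned away from ring A, and by those closures being 4-exo, 5-endo or 7-endo. Slow hydride addition at high dilution should keep direct reduction of the C13' radical below cyclisation, and hydrogen delivery to C15 and not C5 follows from sterics and from formation of the tetrasubstituted C4=C5 alkene.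

Step 28
Reactants: 39 cyclised lactone
Product: 42 O-TBDPS ether of the target (C11=C13 installed), via Mannich base 40 (not isolated), via ammonium iodide 41 (not isolated)
Conditions: LiN(SiMe3)2 (1.1 equiv), THF, −78 °C; CH2=NMe2 iodide, −78 → 0 °C; MeI, MeOH–CH2Cl2, 25 °C; NaHCO3 (aq.), CH2Cl2
Reagents that add atoms: N,N-dimethylmethyleneiminium iodide, C[N+](C)=C.[I-]; iodomethane, CI
Why: Mannich reaction of the lactone enolate with Eschenmoser's salt, N-methylation and Hofmann-type elimination should give the α-methylene lactone; LiN(SiMe3)2 is expected to deprotonate the γ-lactone, whose fixed E-ester geometry makes it several pKa units more acidic than the acetate, while the spirolactone has no α-hydrogen.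

Step 29
Reactants: 42 silyl ether
Product: 43 CNP0299458.1
Conditions: HF·pyridine, pyridine, THF, 0 → 25 °C
Reagents that add atoms: none
Why: Buffered fluoride desilylation should free the primary alcohol without touching the acetate or the α-methylene lactone.

**Compound list**

1 | (R)-epichlorohydrin | ClC[C@H]1CO1 | starting material
2 | (R)-1-chloropent-4-en-2-ol | ClC[C@H](O)CC=C | intermediate
3 | (R)-2-allyloxirane | C=CC[C@H]1OC1 | intermediate
4 | (4R)-4-hydroxy-2-(phenylselanyl)hept-6-enoic acid (epimers at C2) | OC(=O)C([Se]c1ccccc1)C[C@H](O)CC=C | intermediate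
5 | (5R)-5-allyl-3-(phenylselanyl)oxolan-2-one (epimers at C3) | C=CC[C@H]1OC(=O)C([Se]c2ccccc2)C1 | intermediate
6 | (R)-5-allylfuran-2(5H)-one | C=CC[C@H]1OC(=O)C=C1 | intermediate
7 | trimethylsilyl ketene acetal of the Michael adduct | C=CC[C@H]1OC(O[Si](C)(C)C)=C[C@@H]1CC(=O)SCC | intermediate
8 | S-ethyl 2-[(2R,3R)-2-allyl-5-oxooxolan-3-yl]ethanethioate | C=CC[C@H]1OC(=O)C[C@@H]1CC(=O)SCC | intermediate
9 | 1-[(2R,3S)-2-allyl-5-oxooxolan-3-yl]but-3-en-2-one | C=CC[C@H]1OC(=O)C[C@@H]1CC(=O)C=C | intermediate
10 | (3aS,8aR)-3a,4,8,8a-tetrahydro-2H-cyclohepta[b]furan-2,5(3H)-dione | O=C1C=CC[C@H]2OC(=O)C[C@@H]2C1 | intermediate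
11 | C1=C5 trimethylsilyl enol ether of the 10-methyl ketone lactone | C[C@@H]1C[C@H]2OC(=O)C[C@@H]2CC(O[Si](C)(C)C)=C1 | intermediate
12 | 1-(dimethoxymethyl)-10-methyl C5 ketone lactone | C[C@@H]1C[C@H]2OC(=O)C[C@@H]2CC(=O)[C@H]1C(OC)OC | intermediate
13 | spiro glycidic ester at C5 (epoxide epimers) | C[C@@H]1C[C@H]2OC(=O)C[C@@H]2CC3(OC3C(=O)OC)[C@H]1C(OC)OC | intermediate
14 | methyl 2-furoate 3,4-fused to the methyl-bearing seven-membered ring with trans-lactone | COC(=O)c1occ2[C@H](C)C[C@H]3OC(=O)C[C@@H]3Cc12 | intermediate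
15 | dilithium salt of the ring-opened hydroxy diacid | [Li+].[Li+].[O-]C(=O)c1occ2[C@H](C)C[C@@H](O)[C@H](CC(=O)[O-])Cc12 | intermediate
16 | fused 2-furoic acid with trans-lactone | OC(=O)c1occ2[C@H](C)C[C@H]3OC(=O)C[C@@H]3Cc12 | intermediate
17 | (S)-citronellal | C[C@@H](CCC=C(C)C)CC=O | starting material
18 | (S)-citronellal dimethyl acetal | C[C@@H](CCC=C(C)C)CC(OC)OC | intermediate
19 | (S)-6,6-dimethoxy-4-methylhexan-1-ol | C[C@@H](CCCO)CC(OC)OC | intermediate
20 | TBDPS ether of 19 | C[C@@H](CCCO[Si](c1ccccc1)(c1ccccc1)C(C)(C)C)CC(OC)OC | intermediate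
21 | 2-[(S)-2-methyl-5-(TBDPS-oxy)pentyl]-1,3-dithiane | C[C@@H](CCCO[Si](c1ccccc1)(c1ccccc1)C(C)(C)C)CC1SCCCS1 | intermediate
22 | (E)-penta-2,4-dien-1-ol | OC/C=C/C=C | starting material
23 | (2S,3S)-2,3-epoxypent-4-en-1-ol | OC[C@@H]1O[C@H]1C=C | intermediate
24 | triflate of 23 | FC(F)(F)S(=O)(=O)OC[C@@H]1O[C@H]1C=C | intermediate
25 | (2S,3S)-vinyl epoxide with the dithiane at C10' | CC(C)(C)[Si](c1ccccc1)(c1ccccc1)OCCC[C@H](C)CC1(SCCCS1)C[C@@H]1O[C@H]1C=C | intermediate
26 | cis-lactone with CO2Me at C11' (epimers at C11') | CC(C)(C)[Si](c1ccccc1)(c1ccccc1)OCCC[C@H](C)CC1(SCCCS1)C[C@@H]1OC(=O)C(C(=O)OC)[C@@H]1C=C | intermediate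
27 | cis-4-vinyl-5-(dithianylmethyl) lactone | CC(C)(C)[Si](c1ccccc1)(c1ccccc1)OCCC[C@H](C)CC1(SCCCS1)C[C@@H]1OC(=O)C[C@@H]1C=C | intermediate
28 | C10' ketone lactone | CC(C)(C)[Si](c1ccccc1)(c1ccccc1)OCCC[C@H](C)CC(=O)C[C@@H]1OC(=O)C[C@@H]1C=C | intermediate
29 | keto aldehyde (C6' aldehyde) | CC(C)(C)[Si](c1ccccc1)(c1ccccc1)OCCC[C@H](C)CC(=O)C[C@@H]1OC(=O)C[C@@H]1C=O | intermediate
30 | ring A enone, cis-fused lactone | O=C1C[C@@H]2OC(=O)C[C@@H]2C=C1[C@@H](C)CCCO[Si](c1ccccc1)(c1ccccc1)C(C)(C)C | intermediate
31 | seco-eudesmanolide diene lactone (C11'H2, O-TBDPS) | C=C1C[C@@H]2OC(=O)C[C@@H]2C=C1[C@@H](C)CCCO[Si](c1ccccc1)(c1ccccc1)C(C)(C)C | intermediate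
32 | acid chloride of 16 | ClC(=O)c1occ2[C@H](C)C[C@H]3OC(=O)C[C@@H]3Cc12 | intermediate
33 | β-keto lactone (furoyl at C11', epimers at C11') | C=C1C[C@@H]2OC(=O)C(C(=O)c3occ4[C@H](C)C[C@H]5OC(=O)C[C@@H]5Cc34)[C@@H]2C=C1[C@@H](C)CCCO[Si](c1ccccc1)(c1ccccc1)C(C)(C)C | intermediate
34 | 11'-iodomethyl β-keto lactone | C=C1C[C@@H]2OC(=O)[C@@](C(=O)c3occ4[C@H](C)C[C@H]5OC(=O)C[C@@H]5Cc34)(CI)[C@@H]2C=C1[C@@H](C)CCCO[Si](c1ccccc1)(c1ccccc1)C(C)(C)C | intermediate
35 | furylcarbinol (C3 epimers) | C=C1C[C@@H]2OC(=O)[C@@](C(O)c3occ4[C@H](C)C[C@H]5OC(=O)C[C@@H]5Cc34)(CI)[C@@H]2C=C1[C@@H](C)CCCO[Si](c1ccccc1)(c1ccccc1)C(C)(C)C | intermediate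
36 | hydroxy enone (C4 ketone, 2-OH, C3–C11' trans) | C=C1C[C@@H]2OC(=O)[C@](CI)([C@@H]3C(=O)C4=C([C@H]3O)[C@H](C)C[C@H]5OC(=O)C[C@@H]5C4)[C@@H]2C=C1[C@@H](C)CCCO[Si](c1ccccc1)(c1ccccc1)C(C)(C)C | intermediate
37 | acetoxy enone | C=C1C[C@@H]2OC(=O)[C@](CI)([C@@H]3C(=O)C4=C([C@H]3OC(C)=O)[C@H](C)C[C@H]5OC(=O)C[C@@H]5C4)[C@@H]2C=C1[C@@H](C)CCCO[Si](c1ccccc1)(c1ccccc1)C(C)(C)C | intermediate
38 | iodo diene, precursor of the key step | C=C1C[C@@H]2OC(=O)[C@](CI)([C@@H]3C(=C)C4=C([C@H]3OC(C)=O)[C@H](C)C[C@H]5OC(=O)C[C@@H]5C4)[C@@H]2C=C1[C@@H](C)CCCO[Si](c1ccccc1)(c1ccccc1)C(C)(C)C | intermediate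
39 | cyclised bicyclo[2.2.1]heptene, C11 CH2, O-TBDPS | C=C1C[C@@H]2OC(=O)[C@@]3(C[C@@]45C(=C(C)[C@@H]3[C@@H]4OC(C)=O)C[C@H]3CC(=O)O[C@@H]3C[C@H]5C)[C@@H]2C=C1[C@@H](C)CCCO[Si](c1ccccc1)(c1ccccc1)C(C)(C)C | intermediate
40 | 13-(dimethylamino) Mannich base (epimers at C11) | C=C1C[C@@H]2OC(=O)[C@@]3(C[C@@]45C(=C(C)[C@@H]3[C@@H]4OC(C)=O)C[C@H]3C(CN(C)C)C(=O)O[C@@H]3C[C@H]5C)[C@@H]2C=C1[C@@H](C)CCCO[Si](c1ccccc1)(c1ccccc1)C(C)(C)C | intermediate
41 | trimethylammonium iodide of 40 | C=C1C[C@@H]2OC(=O)[C@@]3(C[C@@]45C(=C(C)[C@@H]3[C@@H]4OC(C)=O)C[C@H]3C(C[N+](C)(C)C)C(=O)O[C@@H]3C[C@H]5C)[C@@H]2C=C1[C@@H](C)CCCO[Si](c1ccccc1)(c1ccccc1)C(C)(C)C.[I-] | intermediate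
42 | O-TBDPS ether of the target | C=C1C[C@@H]2OC(=O)[C@@]3(C[C@@]45C(=C(C)[C@@H]3[C@@H]4OC(C)=O)C[C@H]3C(=C)C(=O)O[C@@H]3C[C@H]5C)[C@@H]2C=C1[C@@H](C)CCCO[Si](c1ccccc1)(c1ccccc1)C(C)(C)C | intermediate
43 | CNP0299458.1 | C=C1C[C@@H]2OC(=O)[C@@]3(C[C@@]45C(=C(C)[C@@H]3[C@@H]4OC(C)=O)C[C@H]3C(=C)C(=O)O[C@@H]3C[C@H]5C)[C@@H]2C=C1[C@@H](C)CCCO | target

**Count and risks**

Total: 29 steps. Longest linear sequence: 19 steps (17 to 43 through steps 10–13 and 15–29).

Steps most likely to fail:

- **Step 24.** The hindered carbinol may ionise sluggishly, or the conrotatory closure may show poor facial selectivity. The fallback sets out from 35. Ionic deoxygenation (Et3SiH, BF3·OEt2, CH2Cl2, −78 °C) should give the 2-alkylfuran F1. Photooxygenation (O2, methylene blue, visible light, CH2Cl2, −78 °C; then Me2S) should open the furan to the (Z)-4-oxo-enal F2. A catalytic amine base (Et3N, THF, 0 °C) should then close C2–C3 by intramolecular aldol addition of C3 onto the C2 aldehyde and return to 36. This puts C2 and C3 under thermodynamic control, and an unwanted epimer can be re-equilibrated through retro-aldol opening.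

- **Step 8.** Enolisation of the hindered C5 ketone may outrun Darzens addition.

- **Step 26.** The carbonyl flanked by the C3 substituent may resist the titanium reagent, or the β-acetate may be lost. The fallback sets out from 37. Peterson olefination would be used: addition of Me3SiCH2MgCl premixed with CeCl3 (THF, −78 °C) should give the β-hydroxysilane F3, and acid-induced anti elimination (BF3·OEt2, CH2Cl2, −78 °C) should return to 38.

Further compounds
F1 | step 24 | 2-alkylfuran (C3 as CH2) from deoxygenation of 35 | C=C1C[C@@H]2OC(=O)[C@@](Cc3occ4[C@H](C)C[C@H]5OC(=O)C[C@@H]5Cc34)(CI)[C@@H]2C=C1[C@@H](C)CCCO[Si](c1ccccc1)(c1ccccc1)C(C)(C)C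
F2 | step 24 | (Z)-4-oxo-enal (C4 ketone, C2 aldehyde on the C1=C5 alkene) | C=C1C[C@@H]2OC(=O)[C@@](CC(=O)C3=C(C=O)[C@H](C)C[C@H]4OC(=O)C[C@@H]4C3)(CI)[C@@H]2C=C1[C@@H](C)CCCO[Si](c1ccccc1)(c1ccccc1)C(C)(C)C
F3 | step 26 | C4 tertiary alcohol bearing CH2SiMe3 (epimers at C4) | C=C1C[C@@H]2OC(=O)[C@](CI)([C@@H]3C(O)(C[Si](C)(C)C)C4=C([C@H]3OC(C)=O)[C@H](C)C[C@H]5OC(=O)C[C@@H]5C4)[C@@H]2C=C1[C@@H](C)CCCO[Si](c1ccccc1)(c1ccccc1)C(C)(C)C
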